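**Plan**

- Retrosynthesis: the seven benzyl ethers go last; both C4 carbonyls go back to carbinols; C3–H and C4–O of ring C are cut as water across a C3=C4 double bond; the C3–C8'' bond between the two flavonoid units is cut next (Suzuki); ring C of the upper unit is finally cut at C3–C4 (aldol) and O1–C2 (oxa-Michael) into a salicylaldehyde and a cinnamaldehyde.
- Forward: ring C is formed first, as a 2-aryl-2H-chromene-3-carbaldehyde, by an amine-catalysed oxa-Michael/aldol condensation. The formyl helper on C3 is exchanged for bromine and then boron, the naringenin-derived lower unit is joined at C8'', water is added across C3=C4, both carbinols are oxidised, and hydrogenolysis ends the route.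
- Enabling feature: O1 and C4 sit on neighbouring carbons (C8a, C4a) of ring A, and C2–C3 is the β,α pair of a cinnamyl unit. A formyl group on C3 therefore makes C2 an iminium β-electrophile for O1 and C3 an enamine nucleophile for the C4 aldehyde.
- Stereochemistry: C2'' is bought with (2S)-naringenin; C2 is set by the catalyst in the key step; C3 is relayed from C2 in the hydroboration, which gives the 2,3-cis diaryl array under kinetic control.

Key step: step 3

Remark: (2S)-naringenin is taken as a commercial, enantiomerically pure flavanone.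
Remark: the 2,3-cis relation of the two aryl groups on ring C is the less stable one, so C3 is created late and is never exposed to base once C4 is a ketone; the C4'' carbonyl is parked as a carbinol during the basic and hydridic steps.

**Step 1**
Reactants: 1 2,4,6-trihydroxybenzaldehyde
Product: 2 2,4-bis(benzyloxy)-6-hydroxybenzaldehyde
Conditions: BnBr (2.1 equiv), K2CO3, DMF, rt
Reagents that add atoms: benzyl bromide BrCc1ccccc1
Why: Williamson etherification: with two equivalents of benzyl bromide the 4-hydroxyl and one ortho hydroxyl are alkylated, whereas the remaining ortho hydroxyl, hydrogen-bonded to the formyl group, should stay free.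

**Step 2**
Reactants: 3 3,4-bis(benzyloxy)benzaldehyde
Product: 4 (E)-3-[3,4-bis(benzyloxy)phenyl]prop-2-enal
Conditions: Ph3P=CHCHO, toluene, 80 °C
Reagents that add atoms: (triphenylphosphoranylidene)acetaldehyde O=CC=P(c1ccccc1)(c1ccccc1)c1ccccc1
Why: Wittig olefination with the stabilised formylmethylene ylide should give the (E)-enal by two-carbon homologation.

**Step 3**
Reactants: 2 2,4-bis(benzyloxy)-6-hydroxybenzaldehyde; 4 (E)-3-[3,4-bis(benzyloxy)phenyl]prop-2-enal
Product: 5 (2S)-5,7-bis(benzyloxy)-2-[3,4-bis(benzyloxy)phenyl]-2H-chromene-3-carbaldehyde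
Conditions: (R)-2-[diphenyl(trimethylsilyloxy)methyl]pyrrolidine (20 mol %), 2-nitrobenzoic acid (20 mol %), 4 Å molecular sieves, toluene, rt, dark
Reagents that add atoms: none
Why: The secondary amine condenses with 4 to an (E)-iminium ion, the phenolic oxygen of 2 adds to its β-carbon (oxa-Michael, O1–C2), and the enamine so formed attacks the neighbouring formyl carbon through C3 (intramolecular aldol, C3–C4), after which loss of water and hydrolysis release 5 and the amine. The closest known reaction type is the diarylprolinol silyl ether catalysed domino oxa-Michael/aldol condensation of salicylaldehydes with cinnamaldehydes to 2-aryl-2H-chromene-3-carbaldehydes. Ring C is closed by a 6-(enolexo)-exo-trig aldol addition that forms the C3–C4 bond. C2 is the only new stereocentre and is controlled by the catalyst, whose diphenyl(silyloxy)methyl group screens one face of the iminium β-carbon so that oxygen adds to the open face; by the accepted facial model the (R)-catalyst should give (2S)-5, the spatial arrangement at C2 of the target, and its mirror image is used if the opposite sense is found. The step needs enantioface selection at C2 and conjugate addition ahead of any intermolecular aldol reaction; the ortho placing of OH and CHO in 2 makes the aldol intramolecular and six-membered, and the irreversible dehydration to the conjugated enal withdraws the adduct from the reversible oxa-Michael equilibrium. The formyl group on C3 is the activating helper that makes both bonds possible and is removed in steps 4 and 5.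

**Step 4**
Reactants: 5 (2S)-5,7-bis(benzyloxy)-2-[3,4-bis(benzyloxy)phenyl]-2H-chromene-3-carbaldehyde
Product: 6 (2S)-5,7-bis(benzyloxy)-2-[3,4-bis(benzyloxy)phenyl]-2H-chromene-3-carboxylic acid
Conditions: NaClO2, NaH2PO4, 2-methyl-2-butene, t-BuOH/THF/H2O, 0 °C to rt
Reagents that add atoms: sodium chlorite [Na+].[O-]Cl=O
Why: Pinnick (Lindgren–Kraus) oxidation converts only the formyl group, the hypochlorite by-product being trapped by 2-methyl-2-butene so that the electron-rich rings, the C3=C4 bond and the C2 stereocentre are left alone.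

**Step 5**
Reactants: 6 (2S)-5,7-bis(benzyloxy)-2-[3,4-bis(benzyloxy)phenyl]-2H-chromene-3-carboxylic acid
Product: 7 (2S)-5,7-bis(benzyloxy)-2-[3,4-bis(benzyloxy)phenyl]-3-bromo-2H-chromene
Conditions: NBS (1.05 equiv), LiOAc (0.2 equiv), MeCN/H2O, rt, dark
Reagents that add atoms: N-bromosuccinimide O=C1CCC(=O)N1Br
Why: Catalytic Hunsdiecker-type bromodecarboxylation: the bromonium ion should attack C3 ipso to the carboxylate, because the resulting C4 cation is a 2,4,6-trialkoxybenzyl cation and ring A keeps its aromaticity, and loss of CO2 then gives the vinyl bromide without touching C2.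

**Step 6**
Reactants: 8 (2S)-naringenin
Product: 9 (2S)-5,7-bis(benzyloxy)-2-[4-(benzyloxy)phenyl]chroman-4-one
Conditions: BnOH (3.6 equiv), PPh3, DIAD, THF, 0 °C to 40 °C
Reagents that add atoms: benzyl alcohol OCc1ccccc1
Why: Threefold Mitsunobu etherification alkylates the phenols under neutral conditions (the chelated 5-hydroxyl last), so the flavanone cannot open to the chalcone and C2'' keeps its configuration.

**Step 7**
Reactants: 9 (2S)-5,7-bis(benzyloxy)-2-[4-(benzyloxy)phenyl]chroman-4-one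
Product: 10 (2S)-5,7-bis(benzyloxy)-2-[4-(benzyloxy)phenyl]-8-iodochroman-4-one
Conditions: NIS (1.05 equiv), TFA (cat.), MeCN, 0 °C, dark
Reagents that add atoms: N-iodosuccinimide O=C1CCC(=O)N1I
Why: Electrophilic aromatic iodination of ring A: C8, flanked by the ring oxygen, should react in preference to C6, which is screened by two benzyloxy groups (the 5-O-benzyl group is turned toward C6 by the peri carbonyl), as in iodinations of fully O-alkylated 5,7-dioxygenated flavonoids.

**Step 8**
Reactants: 10 (2S)-5,7-bis(benzyloxy)-2-[4-(benzyloxy)phenyl]-8-iodochroman-4-one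
Product: 11 (2S,4S)-5,7-bis(benzyloxy)-2-[4-(benzyloxy)phenyl]-8-iodochroman-4-ol
Conditions: NaBH4, THF/MeOH, 0 °C
Reagents that add atoms: none
Why: Borohydride reduction with axial hydride delivery to the half-chair bearing an equatorial C2'' aryl group should give the 2,4-cis carbinol (a temporary centre under substrate control); removing the enolisable ketone shields C2'' from base-induced ring opening in step 9 and the carbonyl from borane in step 10.

**Step 9**
Reactants: 7 (2S)-5,7-bis(benzyloxy)-2-[3,4-bis(benzyloxy)phenyl]-3-bromo-2H-chromene; 11 (2S,4S)-5,7-bis(benzyloxy)-2-[4-(benzyloxy)phenyl]-8-iodochroman-4-ol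
Product: 13 (2S)-5,7-bis(benzyloxy)-2-[3,4-bis(benzyloxy)phenyl]-3-[(2S,4S)-5,7-bis(benzyloxy)-2-(4-benzyloxyphenyl)-4-hydroxychroman-8-yl]-2H-chromene, via chromen-3-ylboronate 12 (not isolated)
Conditions: B2pin2 (1.05 equiv), PdCl2(dppf), KOAc, 1,4-dioxane, 80 °C, dark; then 11, Pd(OAc)2, SPhos, aq K3PO4, 60 °C
Reagents that add atoms: none
Why: Miyaura borylation of the alkenyl bromide followed in the same flask by Suzuki–Miyaura coupling with the aryl iodide, SPhos serving the doubly ortho-substituted partner; no stereocentre takes part.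

**Step 10**
Reactants: 13 (2S)-5,7-bis(benzyloxy)-2-[3,4-bis(benzyloxy)phenyl]-3-[(2S,4S)-5,7-bis(benzyloxy)-2-(4-benzyloxyphenyl)-4-hydroxychroman-8-yl]-2H-chromene
Product: 15 (2R,3S,4S)-5,7-bis(benzyloxy)-2-[3,4-bis(benzyloxy)phenyl]-3-[(2S,4S)-5,7-bis(benzyloxy)-2-(4-benzyloxyphenyl)-4-hydroxychroman-8-yl]chroman-4-ol, via C4 alkylborane 14 (not isolated)
Conditions: BH3·THF (excess), THF, 0 °C to rt; then aq NaOH, H2O2, 0 °C
Reagents that add atoms: hydrogen peroxide OO
Why: Hydroboration–oxidation: boron should add to the less substituted C4 and hydrogen to C3 in a syn fashion from the face anti to the C2 aryl group (held pseudoaxial by allylic strain with the C3 aryl group), which sets C3 with the two aryl groups cis, and oxidation with retention gives the C4 carbinol.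

**Step 11**
Reactants: 15 (2R,3S,4S)-5,7-bis(benzyloxy)-2-[3,4-bis(benzyloxy)phenyl]-3-[(2S,4S)-5,7-bis(benzyloxy)-2-(4-benzyloxyphenyl)-4-hydroxychroman-8-yl]chroman-4-ol
Product: 16 (2R,3R)-5,7-bis(benzyloxy)-2-[3,4-bis(benzyloxy)phenyl]-3-[(2S)-5,7-bis(benzyloxy)-2-(4-benzyloxyphenyl)-4-oxochroman-8-yl]chroman-4-one
Conditions: Dess–Martin periodinane (3 equiv), NaHCO3, CH2Cl2, 0 °C to rt
Reagents that add atoms: none
Why: Dess–Martin oxidation converts both benzylic carbinols to the two chromanone carbonyls under buffered, non-basic conditions, so the newly α-keto, benzylic C3–H should not epimerise and neither flavanone ring opens.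

**Step 12**
Reactants: 16 (2R,3R)-5,7-bis(benzyloxy)-2-[3,4-bis(benzyloxy)phenyl]-3-[(2S)-5,7-bis(benzyloxy)-2-(4-benzyloxyphenyl)-4-oxochroman-8-yl]chroman-4-one
Product: 17 (2R,3R)-2-(3,4-dihydroxyphenyl)-5,7-dihydroxy-3-[(2S)-5,7-dihydroxy-2-(4-hydroxyphenyl)-4-oxochroman-8-yl]chroman-4-one
Conditions: H2 (1 atm), Pd(OH)2/C, EtOAc/MeOH, rt
Reagents that add atoms: none
Why: Catalytic hydrogenolysis of the seven benzyl ethers under neutral conditions should leave the aryl ketones, the two cyclic benzylic ethers and the base-sensitive C3 and C2'' centres intact if stopped after debenzylation.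

**Compound list**

1 | 2,4,6-trihydroxybenzaldehyde | O=Cc1c(O)cc(O)cc1O | starting material
2 | 2,4-bis(benzyloxy)-6-hydroxybenzaldehyde | O=Cc1c(O)cc(OCc2ccccc2)cc1OCc1ccccc1 | intermediate
3 | 3,4-bis(benzyloxy)benzaldehyde | O=Cc1ccc(OCc2ccccc2)c(OCc2ccccc2)c1 | starting material
4 | (E)-3-[3,4-bis(benzyloxy)phenyl]prop-2-enal | O=C/C=C/c1ccc(OCc2ccccc2)c(OCc2ccccc2)c1 | intermediate
5 | (2S)-5,7-bis(benzyloxy)-2-[3,4-bis(benzyloxy)phenyl]-2H-chromene-3-carbaldehyde | O=CC1=Cc2c(OCc3ccccc3)cc(OCc3ccccc3)cc2O[C@H]1c1ccc(OCc2ccccc2)c(OCc2ccccc2)c1 | intermediate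
6 | (2S)-5,7-bis(benzyloxy)-2-[3,4-bis(benzyloxy)phenyl]-2H-chromene-3-carboxylic acid | OC(=O)C1=Cc2c(OCc3ccccc3)cc(OCc3ccccc3)cc2O[C@H]1c1ccc(OCc2ccccc2)c(OCc2ccccc2)c1 | intermediate
7 | (2S)-5,7-bis(benzyloxy)-2-[3,4-bis(benzyloxy)phenyl]-3-bromo-2H-chromene | BrC1=Cc2c(OCc3ccccc3)cc(OCc3ccccc3)cc2O[C@H]1c1ccc(OCc2ccccc2)c(OCc2ccccc2)c1 | intermediate
8 | (2S)-naringenin, (2S)-5,7-dihydroxy-2-(4-hydroxyphenyl)chroman-4-one | O=C1C[C@@H](c2ccc(O)cc2)Oc2cc(O)cc(O)c21 | starting material
9 | (2S)-5,7-bis(benzyloxy)-2-[4-(benzyloxy)phenyl]chroman-4-one | O=C1C[C@@H](c2ccc(OCc3ccccc3)cc2)Oc2cc(OCc3ccccc3)cc(OCc3ccccc3)c21 | intermediate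
10 | (2S)-5,7-bis(benzyloxy)-2-[4-(benzyloxy)phenyl]-8-iodochroman-4-one | O=C1C[C@@H](c2ccc(OCc3ccccc3)cc2)Oc2c(I)c(OCc3ccccc3)cc(OCc3ccccc3)c21 | intermediate
11 | (2S,4S)-5,7-bis(benzyloxy)-2-[4-(benzyloxy)phenyl]-8-iodochroman-4-ol (2,4-cis) | O[C@H]1C[C@@H](c2ccc(OCc3ccccc3)cc2)Oc2c(I)c(OCc3ccccc3)cc(OCc3ccccc3)c21 | intermediate
12 | (2R)-5,7-bis(benzyloxy)-2-[3,4-bis(benzyloxy)phenyl]-3-(4,4,5,5-tetramethyl-1,3,2-dioxaborolan-2-yl)-2H-chromene (same spatial arrangement at C2 as 7; the descriptor changes only because boron ranks below carbon) | CC1(C)OB(OC1(C)C)C1=Cc2c(OCc3ccccc3)cc(OCc3ccccc3)cc2O[C@H]1c1ccc(OCc2ccccc2)c(OCc2ccccc2)c1 | intermediate (not isolated)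
13 | (2S)-5,7-bis(benzyloxy)-2-[3,4-bis(benzyloxy)phenyl]-3-[(2S,4S)-5,7-bis(benzyloxy)-2-(4-benzyloxyphenyl)-4-hydroxychroman-8-yl]-2H-chromene | O[C@H]1C[C@@H](c2ccc(OCc3ccccc3)cc2)Oc2c(C3=Cc4c(OCc5ccccc5)cc(OCc5ccccc5)cc4O[C@H]3c3ccc(OCc4ccccc4)c(OCc4ccccc4)c3)c(OCc3ccccc3)cc(OCc3ccccc3)c21 | intermediate
14 | C4 alkylborane of 13, written as the monoalkylborane with the C4'' hydroxyl as its borane ester; boron on C4 and hydrogen on C3 both anti to the C2 aryl group | BO[C@H]1C[C@@H](c2ccc(OCc3ccccc3)cc2)Oc2c([C@H]3[C@H](B)c4c(OCc5ccccc5)cc(OCc5ccccc5)cc4O[C@H]3c3ccc(OCc4ccccc4)c(OCc4ccccc4)c3)c(OCc3ccccc3)cc(OCc3ccccc3)c21 | intermediate (not isolated)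
15 | (2R,3S,4S)-5,7-bis(benzyloxy)-2-[3,4-bis(benzyloxy)phenyl]-3-[(2S,4S)-5,7-bis(benzyloxy)-2-(4-benzyloxyphenyl)-4-hydroxychroman-8-yl]chroman-4-ol (2,3-cis diaryl, 4-hydroxyl trans to both) | O[C@H]1C[C@@H](c2ccc(OCc3ccccc3)cc2)Oc2c([C@H]3[C@H](O)c4c(OCc5ccccc5)cc(OCc5ccccc5)cc4O[C@H]3c3ccc(OCc4ccccc4)c(OCc4ccccc4)c3)c(OCc3ccccc3)cc(OCc3ccccc3)c21 | intermediate
16 | (2R,3R)-5,7-bis(benzyloxy)-2-[3,4-bis(benzyloxy)phenyl]-3-[(2S)-5,7-bis(benzyloxy)-2-(4-benzyloxyphenyl)-4-oxochroman-8-yl]chroman-4-one | O=C1C[C@@H](c2ccc(OCc3ccccc3)cc2)Oc2c([C@H]3C(=O)c4c(OCc5ccccc5)cc(OCc5ccccc5)cc4O[C@H]3c3ccc(OCc4ccccc4)c(OCc4ccccc4)c3)c(OCc3ccccc3)cc(OCc3ccccc3)c21 | intermediate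
17 | (2R,3R)-2-(3,4-dihydroxyphenyl)-5,7-dihydroxy-3-[(2S)-5,7-dihydroxy-2-(4-hydroxyphenyl)-4-oxochroman-8-yl]chroman-4-one | O=C1C[C@@H](c2ccc(O)cc2)Oc2c1c(O)cc(O)c2[C@H]1C(=O)c2c(O)cc(O)cc2O[C@H]1c1ccc(O)c(O)c1 | target

**Step count and risks**

Total step count: 12. Longest linear sequence: 8 steps (1 or 2, then 3, 4, 5, 9, 10, 11, 12).

Steps most likely to fail:

Step 5. Bromination of the very electron-rich ring A (C6 or C8), or bromohydrin formation at C3=C4, may compete with ipso attack at C3. The fallback gives up the formyl-to-bromine exchange, reaches the boronate from 3 and 2 without any electrophilic halogen, and still closes ring C at C3–C4. Aldehyde 3 is alkynylated with trimethylsilylacetylene (Me2Zn, ProPhenol ligand of the antipode that leads to the (R)-carbinol, toluene) to the silylated alkynol F1. K2CO3/MeOH gives the terminal alkynol F2. Mitsunobu reaction with phenol 2 (PPh3, DIAD, THF) gives, with inversion, the propargylic aryl ether F3. Wittig methylenation (Ph3P=CH2, THF) gives the enyne F4. Copper-catalysed α-selective protoboration of the alkyne ((SIMes)CuCl, NaOt-Bu, B2pin2, MeOH, THF) gives the diene boronate F5. Ring-closing metathesis (second-generation Hoveyda–Grubbs catalyst, CH2Cl2, 40 °C) then delivers 12, which is isolated and enters step 9 at the coupling stage. This fallback also bypasses steps 3 and 4.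

Step 9. Cross-coupling at the doubly ortho-substituted iodide may be slow, which leaves time for protodeboronation of 12, hydrodeiodination of 11, or ionisation of the cyclic allyl aryl ether by zerovalent palladium with loss of the C2 configuration. The fallback sets out from 7 and replaces the boron route by a base-free organozinc coupling. Bromine–lithium exchange (t-BuLi, THF, −78 °C) and transmetalation with ZnCl2 give the chromen-3-ylzinc chloride F6. F6 is coupled with 11 in a Negishi reaction at room temperature (Pd(OAc)2, SPhos, THF; excess F6 to cover the free hydroxyl) and comes back at 13.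

Step 10. Boron may be delivered to C3 instead of C4 (followed by β-elimination that opens ring C), or hydrogen may be delivered syn to the C2 aryl group (trans product). The fallback sets out from 13 and sets C3 by enolate protonation instead. Dihydroxylation (OsO4, NMO, acetone/H2O) anti to the C2 aryl group gives the triol F7. Dess–Martin oxidation of its two secondary carbinols gives the 3-hydroxy diketone F8. SmI2 (THF/MeOH, −78 °C) cleaves the C3–O bond next to the C4 ketone, and the samarium enolate is protonated kinetically on the face anti to the pseudoaxial C2 aryl group, which should give 16 with the cis diaryl array.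

**Further compounds**

F1 | step 5 | (1R)-1-[3,4-bis(benzyloxy)phenyl]-3-(trimethylsilyl)prop-2-yn-1-ol | O[C@@H](C#C[Si](C)(C)C)c1ccc(OCc2ccccc2)c(OCc2ccccc2)c1
F2 | step 5 | (1S)-1-[3,4-bis(benzyloxy)phenyl]prop-2-yn-1-ol | O[C@@H](C#C)c1ccc(OCc2ccccc2)c(OCc2ccccc2)c1
F3 | step 5 | 2,4-bis(benzyloxy)-6-{[(1R)-1-[3,4-bis(benzyloxy)phenyl]prop-2-yn-1-yl]oxy}benzaldehyde | O=Cc1c(O[C@H](C#C)c2ccc(OCc3ccccc3)c(OCc3ccccc3)c2)cc(OCc2ccccc2)cc1OCc1ccccc1
F4 | step 5 | 1,5-bis(benzyloxy)-3-{[(1R)-1-[3,4-bis(benzyloxy)phenyl]prop-2-yn-1-yl]oxy}-2-ethenylbenzene | C=Cc1c(O[C@H](C#C)c2ccc(OCc3ccccc3)c(OCc3ccccc3)c2)cc(OCc2ccccc2)cc1OCc1ccccc1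
F5 | step 5 | 1,5-bis(benzyloxy)-3-{[(1R)-1-[3,4-bis(benzyloxy)phenyl]-2-(4,4,5,5-tetramethyl-1,3,2-dioxaborolan-2-yl)prop-2-en-1-yl]oxy}-2-ethenylbenzene | C=Cc1c(O[C@H](C(=C)B2OC(C)(C)C(C)(C)O2)c2ccc(OCc3ccccc3)c(OCc3ccccc3)c2)cc(OCc2ccccc2)cc1OCc1ccccc1
F6 | step 9 | [(2S)-5,7-bis(benzyloxy)-2-[3,4-bis(benzyloxy)phenyl]-2H-chromen-3-yl]zinc chloride | Cl[Zn]C1=Cc2c(OCc3ccccc3)cc(OCc3ccccc3)cc2O[C@H]1c1ccc(OCc2ccccc2)c(OCc2ccccc2)c1
F7 | step 10 | 3,4-cis-diol of 13: 5,7-bis(benzyloxy)-2-[3,4-bis(benzyloxy)phenyl]-3-[(2S,4S)-5,7-bis(benzyloxy)-2-(4-benzyloxyphenyl)-4-hydroxychroman-8-yl]chroman-3,4-diol, both new hydroxyls anti to the C2 aryl group | O[C@H]1C[C@@H](c2ccc(OCc3ccccc3)cc2)Oc2c([C@@]3(O)[C@H](O)c4c(OCc5ccccc5)cc(OCc5ccccc5)cc4O[C@H]3c3ccc(OCc4ccccc4)c(OCc4ccccc4)c3)c(OCc3ccccc3)cc(OCc3ccccc3)c21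
F8 | step 10 | 5,7-bis(benzyloxy)-2-[3,4-bis(benzyloxy)phenyl]-3-[(2S)-5,7-bis(benzyloxy)-2-(4-benzyloxyphenyl)-4-oxochroman-8-yl]-3-hydroxychroman-4-one, 3-hydroxyl anti to the C2 aryl group | O=C1C[C@@H](c2ccc(OCc3ccccc3)cc2)Oc2c([C@@]3(O)C(=O)c4c(OCc5ccccc5)cc(OCc5ccccc5)cc4O[C@H]3c3ccc(OCc4ccccc4)c(OCc4ccccc4)c3)c(OCc3ccccc3)cc(OCc3ccccc3)c21
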